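**Retrosynthetic overview**
1. Numbering (daucane): C1 = methyl-bearing ring-fusion carbon, C2/C3 = CH2 groups of ring A, C4 = carbinol carbon with the isopropyl group, C5 = ring-fusion CH, C6 = aroyloxy carbon, C7 = CH2, C8 = methyl-bearing alkene carbon, C9 = alkene CH, C10 = angeloyloxy carbon. Ring A is the cyclopentane and ring B the cycloheptene. With the C1 methyl called β, the target has 5α-H, 4β-OH, 6α-O and 10α-O.
2. Late disconnections: the two esters come off last (C10 angelate, C6 4-hydroxybenzoate). C4(OH)(i-Pr) comes from a C4 ketone and an isopropyl nucleophile, 6α-OH from a C6 ketone by hydride delivery from the 4β-oxygen, and the C8 methyl from a C8 enol triflate.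
3. Key disconnection: ring B is cut at C6–C7 and C1–C10. This gives cyclopentenyl acylsilane 6 (C1–C6, ring A bought ready-made) and the lithium dienolate of 4-(PMB-oxy)butenone 9 (C7–C10).
4. Enabling feature: in ring B, C7H2 lies between oxygenated C6 and C8 of the C8=C9 alkene, and the other two sp3 ring atoms C1 and C10 are neighbours. At the ketone level of C6 and C8 this is a cyclohepta-1,4-diene (C5=C6 enol ether, C8=C9 enolate), the retron of a cis-divinylcyclopropane [3,3] shift. C6 and C8 are both carbonyl carbons and can be joined by Brook polarity reversal.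
5. Ring order: ring A (present in 1), then a transient cyclopropane C6–C7–C8, then ring B by three-to-seven ring expansion (last ring closed).

Key step: step 6

Remark: α/β descriptors follow the convention of line 1, and the SMILES strings are authoritative. TBS = tert-butyldimethylsilyl, PMB = 4-methoxybenzyl. Compounds 1, 7, 8, 24 and 29 are taken as catalogue compounds.

**Step 1**
Reactants: 1 2-bromo-3-methylcyclopent-2-en-1-one
Product: 2 (1S)-2-bromo-3-methylcyclopent-2-en-1-ol
Conditions: (R)-2-methyl-CBS-oxazaborolidine (10 mol %), BH3·SMe2, THF, −20 °C; MeOH quench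
Reagents that add atoms: none
Why: Corey–Bakshi–Shibata reduction in which the bromoalkenyl arm of the α-bromoenone plays the large group, so that the (R)-catalyst should give the (S)-carbinol, the temporary C4 stereocentre (4β-O) from which all other centres descend.

**Step 2**
Reactants: 2 (1S)-2-bromo-3-methylcyclopent-2-en-1-ol
Product: 3 (1S)-2-bromo-3-methylcyclopent-2-en-1-yl TBS ether
Conditions: TBSCl, imidazole, DMF, rt
Reagents that add atoms: tert-butyldimethylsilyl chloride, CC(C)(C)[Si](C)(C)Cl
Why: Standard silylation of a secondary allylic alcohol; the bulky silyl ether is the later face-blocking group and no stereocentre is touched.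

**Step 3**
Reactants: 3 (1S)-2-bromo-3-methylcyclopent-2-en-1-yl TBS ether
Product: 5 [(5S)-5-(tert-butyldimethylsilyloxy)-2-methylcyclopent-1-en-1-yl](morpholin-4-yl)methanone, via alkenyllithium 4 (not isolated)
Conditions: t-BuLi (2.1 equiv), Et2O, −78 °C; then morpholine-4-carbonyl chloride, −78 → 0 °C
Reagents that add atoms: morpholine-4-carbonyl chloride, O=C(Cl)N1CCOCC1
Why: Bromine–lithium exchange followed by acylation of the alkenyllithium with a carbamoyl chloride; the ring forbids β-elimination of the silyloxy group from 4, C4 is untouched and the new carbonyl carbon is C6.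

**Step 4**
Reactants: 5 morpholine amide
Product: 6 [(5S)-5-(tert-butyldimethylsilyloxy)-2-methylcyclopent-1-en-1-yl][dimethyl(phenyl)silyl]methanone (acylsilane)
Conditions: PhMe2SiLi (THF solution from PhMe2SiCl and Li), THF, −78 °C; sat. NH4Cl at −78 °C
Reagents that add atoms: dimethyl(phenyl)silyllithium, [Li][Si](C)(C)c1ccccc1
Why: Acylsilane synthesis by addition of a silyllithium to a morpholine amide, whose stable tetrahedral adduct prevents over-addition and collapses only on the cold quench; conjugate attack is blocked by the fully substituted β-carbon.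

**Step 5**
Reactants: 7 (3E)-4-methoxybut-3-en-2-one; 8 4-methoxybenzyl alcohol
Product: 9 (3E)-4-[(4-methoxybenzyl)oxy]but-3-en-2-one
Conditions: pyridinium p-toluenesulfonate (5 mol %), toluene, 80 °C, MeOH distilled off
Reagents that add atoms: none
Why: Acid-catalysed addition–elimination (vinylogous transesterification) driven by removal of methanol; the thermodynamic E-enol ether is kept, and this geometry later encodes C10.

**Step 6**
Reactants: 6 acylsilane; 9 (3E)-4-[(4-methoxybenzyl)oxy]but-3-en-2-one
Product: 14 hydroazulene enol triflate (C8-OTf; C5=C6-OSiMe2Ph; 1β-Me; 4β-OTBS; 10α-OPMB), via lithium dienolate 10 (not isolated), via silyl carbinolate 11 (not isolated), via divinylcyclopropanolate 12 (not isolated), via ring B enolate 13 (not isolated)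
Conditions: LiN(i-Pr)2, THF, −78 °C, 9; add 6, −78 → −30 °C; recool to −78 °C, N-(5-chloro-2-pyridyl)bis(trifluoromethanesulfonimide), −78 → −40 °C
Reagents that add atoms: N-(5-chloro-2-pyridyl)bis(trifluoromethanesulfonimide), O=S(=O)(N(c1ccc(Cl)cn1)S(=O)(=O)C(F)(F)F)C(F)(F)F
Why: Dienolate 10 adds 1,2 to the acylsilane carbonyl (C6–C7 bond) to give 11, whose 1,2-Brook shift moves silicon from C6 to oxygen and turns the former acyl carbon into a siloxyallyl carbanion that closes 3-exo-trig onto the C8 ketone, so that two carbonyl carbons (C6 and C8) are joined by polarity reversal in cis-dialkenylcyclopropanolate 12. The alkoxide-accelerated [3,3] shift of 12 (anionic oxy-Cope of a cis-divinylcyclopropane through the only possible boat transition state) breaks C6–C8, makes C1–C10 and so closes ring B by three-to-seven ring expansion, releasing enolate 13 with its double bond fixed at C8=C9, which the triflimide traps at −78 °C. The closest known reaction type is the Brook-rearrangement-mediated [3+4] annulation of acryloylsilanes with lithium enolates of alkenyl methyl ketones, followed by ordinary regiospecific enolate triflation. The absolute sense comes from C4: allylic 1,3-strain with the C6 substituents holds the C4–H bond in the plane of the siloxyallyl anion, the 4β-OTBS group covers the β face, C8 therefore bonds to C6 on the α face, and the suprafacial shift hands this face on to C1, which makes the new C1–C10 bond α and the methyl β. C10 is set relative to C1 by the stereospecificity of the boat, because the two substituents that stand trans to the cyclopropane on their alkenes (ring carbon C2 on C1, OPMB on C10 of the E-enol ether) end up cis, which is the 10α-oxygen/1β-methyl relation of the target. The step needs 1,2- over 1,4-addition (secured by the fully substituted β-carbon C1), a cis-dialkenyl cyclopropane (the lithium-bridged syn arrangement of the two oxygens places both alkenyl groups cis) and survival of β-alkoxy enolate 13 against loss of the C10 alkoxide (the C10–O bond is pseudo-equatorial, close to the nodal plane of the enolate, and the trap is applied cold).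

**Step 7**
Reactants: 14 hydroazulene enol triflate
Product: 15 8-methyl diene (C8(Me)=C9; C5=C6-OSiMe2Ph; 1β-Me; 4β-OTBS; 10α-OPMB)
Conditions: MeMgBr, Fe(acac)3 (5 mol %), THF/NMP, −30 °C
Reagents that add atoms: methylmagnesium bromide, C[Mg]Br
Why: Iron-catalysed Kumada-type cross-coupling of an alkenyl triflate with a methyl Grignard reagent, fast at low temperature and blind to silyl enol ether, silyl ether and benzyl-type ether; it installs the C8 methyl group with the alkene fixed at C8=C9.

**Step 8**
Reactants: 15 8-methyl diene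
Product: 17 trans-fused β-hydroxy ketone (C6=O; 5α-H; 4β-OH; 10α-OPMB), via silyloxy ketone 16 (not isolated)
Conditions: HF·pyridine, pyridine, THF, −20 °C → rt
Reagents that add atoms: none
Why: Protodesilylation of the labile enol silane precedes cleavage of the alkyl TBS ether, so that C5 is protonated while the β face is still covered by the angular methyl and the 4β-OTBS group and the proton should enter from the α face (5α-H, trans fusion, afterwards supported by the O4–H···O=C6 hydrogen bond possible only in this epimer); the buffered medium should leave the C8=C9 alkene out of conjugation.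

**Step 9**
Reactants: 17 trans-fused β-hydroxy ketone
Product: 18 4β-acetoxy-6α-ol (5α-H; 10α-OPMB)
Conditions: CH3CHO (10 equiv), SmI2 (30 mol %), THF, −10 °C
Reagents that add atoms: acetaldehyde, CC=O
Why: Evans–Tishchenko reduction, in which acetaldehyde bound through the 4β-oxygen inside a trivalent samarium chelate with the C6 carbonyl passes its hydride to the β face of C6; this should give the equatorial 6α (1,3-anti) alcohol and leaves O4 acetylated, so that the two secondary oxygens are told apart, and an epimer with C6 trans to O4 cannot reach this transition state.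

**Step 10**
Reactants: 18 4β-acetoxy-6α-ol
Product: 19 4β-acetoxy-6α-OTBS compound
Conditions: TBSOTf, 2,6-lutidine, CH2Cl2, −78 → 0 °C
Reagents that add atoms: tert-butyldimethylsilyl trifluoromethanesulfonate, CC(C)(C)[Si](C)(C)OS(=O)(=O)C(F)(F)F
Why: Silylation of the free 6α-alcohol under a non-nucleophilic base, cold enough to avoid 1,3-acetyl migration; a silyl ether is chosen because it is a poor leaving group β to the coming C4 ketone.

**Step 11**
Reactants: 19 4β-acetoxy-6α-OTBS compound
Product: 20 4β-ol (6α-OTBS; 10α-OPMB)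
Conditions: K2CO3, MeOH, rt
Reagents that add atoms: none
Why: Base-catalysed methanolysis (transesterification) of the only ester; silyl and benzyl-type ethers are inert and no epimerisable centre is present.

**Step 12**
Reactants: 20 4β-ol
Product: 21 C4 ketone (5α-H; 6α-OTBS; 10α-OPMB)
Conditions: Dess–Martin periodinane, CH2Cl2, 0 °C → rt
Reagents that add atoms: none
Why: Dess–Martin oxidation under near-neutral conditions, chosen so that C5 (now α to the ketone) is not epimerised and the β-silyloxy group is not eliminated; the temporary C4 stereocentre is erased after it has done its work.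

**Step 13**
Reactants: 21 C4 ketone
Product: 22 4β-hydroxy-4α-isopropyl compound (6α-OTBS; 10α-OPMB)
Conditions: i-PrMgCl, LaCl3·2LiCl (1 equiv), THF, 0 °C; aq. NH4Cl
Reagents that add atoms: isopropylmagnesium chloride, CC(C)[Mg]Cl
Why: Lanthanide-promoted Grignard 1,2-addition (the soluble lanthanum salt suppresses enolisation and β-hydride reduction of cyclopentanones by secondary Grignard reagents); the nucleophile should enter from the α face, anti to the pseudo-axial 1β-methyl and to the C5–C6 bond, which gives the 4β-OH/4α-isopropyl centre of the target.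

**Step 14**
Reactants: 22 4β-hydroxy-4α-isopropyl compound
Product: 23 4β,6α-diol (10α-OPMB)
Conditions: HF·pyridine, THF, 0 °C → rt
Reagents that add atoms: none
Why: Fluoride-mediated cleavage of the secondary TBS ether under mildly acidic conditions that leave the tertiary alcohol, the PMB ether and the alkene untouched.

**Step 15**
Reactants: 24 4-hydroxybenzoic acid
Product: 26 4-(tert-butyldimethylsilyloxy)benzoic acid, via bis-silyl derivative 25 (not isolated)
Conditions: TBSCl (2.2 equiv), imidazole, DMF, rt; then AcOH/H2O/THF, rt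
Reagents that add atoms: tert-butyldimethylsilyl chloride, CC(C)(C)[Si](C)(C)Cl
Why: Exhaustive silylation followed by selective hydrolysis of the far more labile silyl ester, the standard way to O-silylated hydroxybenzoic acids.

**Step 16**
Reactants: 23 4β,6α-diol; 26 4-(tert-butyldimethylsilyloxy)benzoic acid
Product: 27 6α-[4-(TBSO)benzoyloxy]-4β-ol (10α-OPMB)
Conditions: DCC, DMAP (cat.), CH2Cl2, rt
Reagents that add atoms: none
Why: Steglich esterification; only the secondary 6α-alcohol is acylated because the tertiary 4β-alcohol is too hindered, and the C6–O bond is not broken, so its configuration is kept.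

**Step 17**
Reactants: 27 6α-aroyloxy PMB ether
Product: 28 10α-ol (6α-[4-(TBSO)benzoyloxy]; 4β-OH)
Conditions: DDQ, CH2Cl2/pH 7 buffer, 0 °C
Reagents that add atoms: none
Why: Oxidative cleavage of the 4-methoxybenzyl ether by DDQ (hydride abstraction, hydrolysis of the oxocarbenium ion); ester, aryl silyl ether, tertiary alcohol and trisubstituted alkene are inert and the C10–O bond is not broken.

**Step 18**
Reactants: 28 10α-ol; 29 angelic acid [(2Z)-2-methylbut-2-enoic acid]
Product: 31 O-TBS-protected target (10α-angelate), via mixed anhydride 30 (not isolated)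
Conditions: 29, 2,4,6-trichlorobenzoyl chloride, Et3N, toluene, rt; then 28, 75 °C
Reagents that add atoms: none
Why: Yamaguchi-type acylation through the mixed anhydride without a nucleophilic catalyst, the conditions known to transfer the angeloyl group without Z-to-E isomerisation; the neopentyl allylic 10α-alcohol reacts on heating while the tertiary alcohol does not, and C10 keeps its configuration.

**Step 19**
Reactants: 31 O-TBS-protected target
Product: 32 target, (3R,3aS,4S,8R,8aS)-3-hydroxy-4-[(4-hydroxybenzoyl)oxy]-6,8a-dimethyl-3-(propan-2-yl)-1,2,3,3a,4,5,8,8a-octahydroazulen-8-yl (2Z)-2-methylbut-2-enoate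
Conditions: Bu4NF, AcOH, THF, 0 °C
Reagents that add atoms: none
Why: Buffered fluoride cleaves the aryl silyl ether quickly at 0 °C, and acetic acid keeps the medium non-basic so that neither ester migrates or cleaves and the angelate stays Z.

**Compound list**

| No. | Name | SMILES | Role |
|---|---|---|---|
| 1 | 2-bromo-3-methylcyclopent-2-en-1-one | CC1=C(Br)C(=O)CC1 | starting material |
| 2 | (1S)-2-bromo-3-methylcyclopent-2-en-1-ol | BrC1=C(C)CC[C@@H]1O | intermediate |
| 3 | (1S)-2-bromo-3-methylcyclopent-2-en-1-yl TBS ether | BrC1=C(C)CC[C@@H]1O[Si](C)(C)C(C)(C)C | intermediate |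
| 4 | [(5S)-5-(TBSO)-2-methylcyclopent-1-en-1-yl]lithium | [Li]C1=C(C)CC[C@@H]1O[Si](C)(C)C(C)(C)C | intermediate |
| 5 | [(5S)-5-(TBSO)-2-methylcyclopent-1-en-1-yl](morpholin-4-yl)methanone | O=C(N1CCOCC1)C2=C(C)CC[C@@H]2O[Si](C)(C)C(C)(C)C | intermediate |
| 6 | [(5S)-5-(TBSO)-2-methylcyclopent-1-en-1-yl][dimethyl(phenyl)silyl]methanone | O=C([Si](C)(C)c1ccccc1)C2=C(C)CC[C@@H]2O[Si](C)(C)C(C)(C)C | intermediate |
| 7 | (3E)-4-methoxybut-3-en-2-one | CO/C=C/C(C)=O | starting material |
| 8 | 4-methoxybenzyl alcohol | COc1ccc(CO)cc1 | starting material |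
| 9 | (3E)-4-[(4-methoxybenzyl)oxy]but-3-en-2-one | CC(=O)/C=C/OCc1ccc(OC)cc1 | intermediate |
| 10 | lithium (3E)-4-[(4-methoxybenzyl)oxy]buta-1,3-dien-2-olate | [Li]OC(=C)/C=C/OCc1ccc(OC)cc1 | intermediate |
| 11 | lithium α-silyl carbinolate from 1,2-addition of 10 to 6 (C6 configuration undefined, erased in the Brook shift) | [Li]OC(CC(=O)/C=C/OCc1ccc(OC)cc1)([Si](C)(C)c2ccccc2)C3=C(C)CC[C@@H]3O[Si](C)(C)C(C)(C)C | intermediate |
| 12 | lithium cis-dialkenylcyclopropanolate (C6–C7–C8 ring; both oxygens cis, both alkenyl groups cis; C8 on the α face of ring A) | [Li]O[C@]1(/C=C/OCc2ccc(OC)cc2)C[C@@]1(O[Si](C)(C)c3ccccc3)C4=C(C)CC[C@@H]4O[Si](C)(C)C(C)(C)C | intermediate |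
| 13 | lithium C8=C9 enolate of the hydroazulene (C5=C6-OSiMe2Ph; 1β-Me; 4β-OTBS; 10α-OPMB) | COc1ccc(CO[C@@H]2C=C(O[Li])CC(O[Si](C)(C)c3ccccc3)=C4[C@]2(C)CC[C@@H]4O[Si](C)(C)C(C)(C)C)cc1 | intermediate |
| 14 | hydroazulene C8 enol triflate (C5=C6-OSiMe2Ph; 1β-Me; 4β-OTBS; 10α-OPMB) | COc1ccc(CO[C@@H]2C=C(OS(=O)(=O)C(F)(F)F)CC(O[Si](C)(C)c3ccccc3)=C4[C@]2(C)CC[C@@H]4O[Si](C)(C)C(C)(C)C)cc1 | intermediate |
| 15 | 8-methyl diene (C8(Me)=C9; C5=C6-OSiMe2Ph; 4β-OTBS; 10α-OPMB) | COc1ccc(CO[C@@H]2C=C(C)CC(O[Si](C)(C)c3ccccc3)=C4[C@]2(C)CC[C@@H]4O[Si](C)(C)C(C)(C)C)cc1 | intermediate |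
| 16 | trans-fused C6 ketone, 4β-OTBS, 5α-H | COc1ccc(CO[C@@H]2C=C(C)CC(=O)[C@@H]3[C@]2(C)CC[C@@H]3O[Si](C)(C)C(C)(C)C)cc1 | intermediate |
| 17 | trans-fused C6 ketone, 4β-OH, 5α-H | COc1ccc(CO[C@@H]2C=C(C)CC(=O)[C@@H]3[C@]2(C)CC[C@@H]3O)cc1 | intermediate |
| 18 | 4β-acetoxy-6α-ol | COc1ccc(CO[C@@H]2C=C(C)C[C@H](O)[C@@H]3[C@]2(C)CC[C@@H]3OC(C)=O)cc1 | intermediate |
| 19 | 4β-acetoxy-6α-OTBS compound | COc1ccc(CO[C@@H]2C=C(C)C[C@H](O[Si](C)(C)C(C)(C)C)[C@@H]3[C@]2(C)CC[C@@H]3OC(C)=O)cc1 | intermediate |
| 20 | 4β-ol, 6α-OTBS | COc1ccc(CO[C@@H]2C=C(C)C[C@H](O[Si](C)(C)C(C)(C)C)[C@@H]3[C@]2(C)CC[C@@H]3O)cc1 | intermediate |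
| 21 | C4 ketone, 6α-OTBS, 5α-H | COc1ccc(CO[C@@H]2C=C(C)C[C@H](O[Si](C)(C)C(C)(C)C)[C@@H]3[C@]2(C)CCC3=O)cc1 | intermediate |
| 22 | 4β-hydroxy-4α-isopropyl, 6α-OTBS, 10α-OPMB | COc1ccc(CO[C@@H]2C=C(C)C[C@H](O[Si](C)(C)C(C)(C)C)[C@@H]3[C@]2(C)CC[C@@]3(O)C(C)C)cc1 | intermediate |
| 23 | 4β,6α-diol, 10α-OPMB | COc1ccc(CO[C@@H]2C=C(C)C[C@H](O)[C@@H]3[C@]2(C)CC[C@@]3(O)C(C)C)cc1 | intermediate |
| 24 | 4-hydroxybenzoic acid | OC(=O)c1ccc(O)cc1 | starting material |
| 25 | tert-butyldimethylsilyl 4-(tert-butyldimethylsilyloxy)benzoate | CC(C)(C)[Si](C)(C)OC(=O)c1ccc(O[Si](C)(C)C(C)(C)C)cc1 | intermediate |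
| 26 | 4-(tert-butyldimethylsilyloxy)benzoic acid | OC(=O)c1ccc(O[Si](C)(C)C(C)(C)C)cc1 | intermediate |
| 27 | 6α-[4-(TBSO)benzoyloxy]-4β-ol, 10α-OPMB | COc1ccc(CO[C@@H]2C=C(C)C[C@H](OC(=O)c3ccc(O[Si](C)(C)C(C)(C)C)cc3)[C@@H]4[C@]2(C)CC[C@@]4(O)C(C)C)cc1 | intermediate |
| 28 | 10α-ol, 6α-[4-(TBSO)benzoyloxy], 4β-OH | O[C@@H]1C=C(C)C[C@H](OC(=O)c2ccc(O[Si](C)(C)C(C)(C)C)cc2)[C@@H]3[C@]1(C)CC[C@@]3(O)C(C)C | intermediate |
| 29 | angelic acid, (2Z)-2-methylbut-2-enoic acid | C/C=C(/C)C(=O)O | starting material |
| 30 | angelic 2,4,6-trichlorobenzoic anhydride | C/C=C(/C)C(=O)OC(=O)c1c(Cl)cc(Cl)cc1Cl | intermediate |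
| 31 | O-TBS-protected target | C/C=C(/C)C(=O)O[C@@H]1C=C(C)C[C@H](OC(=O)c2ccc(O[Si](C)(C)C(C)(C)C)cc2)[C@@H]3[C@]1(C)CC[C@@]3(O)C(C)C | intermediate |
| 32 | target, 10α-angeloyloxy-6α-(4-hydroxybenzoyloxy)-4β-hydroxydauc-8-ene | C/C=C(/C)C(=O)O[C@@H]1C=C(C)C[C@H](OC(=O)c2ccc(O)cc2)[C@@H]2[C@]1(C)CC[C@@]2(O)C(C)C | target |

**Step count**
- Total step count: 19.
- Longest linear sequence: 17 (steps 1–4, 6–14, 16–19).

**Steps most likely to fail**

*Step 6.* The Brook shift and cyclopropane closure may be slow at the crowded acylsilane. The C10 alkoxide may also be lost from the β-alkoxy enolate before it is triflated.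

The fallback is a carbene-transfer formal [4+3], known for alkenyl Fischer-type carbene complexes and 1,3-dienes. Here C8 already carries its methyl group and no enolate is formed. It sets out from 3 and 9 and comes back at 17.
- Bromide 3 is lithiated as in step 3 (4) and added to Cr(CO)6 to give lithium acylchromate F1. O-Methylation with Me3OBF4 gives the pentacarbonyl(methoxy)(cyclopentenyl)carbene complex of zerovalent chromium F2.
- Enone 9 is methylenated with Ph3P=CH2 to (E)-1-[(4-methoxybenzyl)oxy]-3-methylbuta-1,3-diene F3.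
- Heating F2 with F3 (toluene, 80 °C) should cyclopropanate the terminal 1,1-disubstituted alkene on the face anti to the OTBS group. This gives methoxy-substituted cis-divinylcyclopropane F4, which rearranges in the flask to bicyclic methyl enol ether F5.
- Aqueous HF in MeCN hydrolyses the enol ether (through 16) and removes the TBS group, which rejoins the route at 17.

*Step 8.* Facial selectivity in the protonation of C5 may be poor, C5 may epimerise afterwards, or the C8=C9 alkene may drift into conjugation.

The fallback does not fix C5 by kinetic protonation. It couples reversible C5 epimerisation to an epimer-selective, hydroxyl-directed reduction. It sets out from 17 (whatever its composition at C5) and comes back at 20.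
- The ketone is treated with Me4NBH(OAc)3 in MeCN/AcOH.
- This reagent reduces a ketone only after exchange onto a neighbouring hydroxyl, and only the trans-fused epimer holds C6=O within reach of the 4β-oxygen.
- That epimer alone is therefore drained, while recovered ketone is re-equilibrated (cat. DBU) and recycled. This should give 4β,6α-diol F6.
- The equatorial 6α-OH of F6 is silylated selectively (TBSCl, imidazole) over the pseudo-axial 4β-OH, which is 1,3-syn to the angular methyl. The product is 20.

*Step 13.* The branched Grignard reagent may enolise hindered ketone 21 or reduce it by β-hydride transfer, and the C6 silyloxy group may be lost by β-elimination.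

The fallback sets out from 21 and comes back at 22.
- The flat, β-hydride-free nucleophile isopropenyllithium/CeCl3 (THF, −78 °C) is added from the same α face to give isopropenyl carbinol F7.
- The 1,1-disubstituted alkene of F7 is hydrogenated chemoselectively with RhCl(PPh3)3/H2 (benzene/EtOH). This leaves the trisubstituted C8=C9 alkene and the PMB ether in place and gives 22.

**Further compounds**
F1 | step 6 | lithium acylchromate from 4 and Cr(CO)6 | [Li]OC(=[Cr](=C=O)(=C=O)(=C=O)(=C=O)=C=O)C1=C(C)CC[C@@H]1O[Si](C)(C)C(C)(C)C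
F2 | step 6 | pentacarbonyl{methoxy[(5S)-5-(TBSO)-2-methylcyclopent-1-en-1-yl]carbene}chromium | COC(=[Cr](=C=O)(=C=O)(=C=O)(=C=O)=C=O)C1=C(C)CC[C@@H]1O[Si](C)(C)C(C)(C)C
F3 | step 6 | (E)-1-[(4-methoxybenzyl)oxy]-3-methylbuta-1,3-diene | C=C(C)/C=C/OCc1ccc(OC)cc1
F4 | step 6 | cis-divinylcyclopropane (C6-OMe, C8-Me) | C[C@]1(/C=C/OCc2ccc(OC)cc2)C[C@@]1(OC)C3=C(C)CC[C@@H]3O[Si](C)(C)C(C)(C)C
F5 | step 6 | bicyclic methyl enol ether (C5=C6-OMe; C8(Me)=C9; 4β-OTBS; 10α-OPMB) | COc1ccc(CO[C@@H]2C=C(C)CC(OC)=C3[C@]2(C)CC[C@@H]3O[Si](C)(C)C(C)(C)C)cc1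
F6 | step 8 | 4β,6α-diol (secondary C4 carbinol; 10α-OPMB) | COc1ccc(CO[C@@H]2C=C(C)C[C@H](O)[C@@H]3[C@]2(C)CC[C@@H]3O)cc1
F7 | step 13 | 4β-hydroxy-4α-isopropenyl compound (6α-OTBS; 10α-OPMB) | COc1ccc(CO[C@@H]2C=C(C)C[C@H](O[Si](C)(C)C(C)(C)C)[C@@H]3[C@]2(C)CC[C@@]3(O)C(C)=C)cc1
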